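Take the time of reading first: every flask is read at 6.0 min, so the question is how much target has formed by then from one charge at different temperatures.

| setting | blue | green | Tuesday's | Wednesday's | Monday's | Saturday's |
|---|---|---|---|---|---|---|
| substrate | 0.48 M | 0.72 M | 0.96 M | 0.96 M | 0.96 M | 0.96 M |
| coupling partner | 0.912 M | 0.912 M | 0.912 M | 0.912 M | 0.912 M | 0.912 M |
| other conformer | 0.24 M | 0.24 M | 0.240 M | 0.240 M | 0.240 M | 0.240 M |
| temperature | −35 °C | 15 °C | 30 °C | 0 °C | −30 °C | 60 °C |
| remark | run made earlier | run made earlier |  |  |  |  |
| time |  |  | 6.0 min | 6.0 min | 6.0 min | 6.0 min |

| run | time / min | target / % |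
|---|---|---|
| blue | 40.0 | 0.5 |
| blue | 80.0 | 0.2 |
| blue | 120 | 0.3 |
| blue | 150 | 0.1 |
| green | 1.00 | 1.2 |
| green | 2.00 | 2.3 |
| green | 5.00 | 6.6 |
| green | 12.0 | 10.2 |

(scatter of a reading: 0.5 percentage points)

- the flask with the highest amount of target, in percent of the substrate and other conformer together charged ("all alike" if they lie within 1.5 percentage points) (Tuesday's / Wednesday's / Monday's / Saturday's / all alike)
- final target, as a percentage of the substrate and other conformer together charged, in Tuesday's
- final target, as a percentage of the substrate and other conformer together charged, in Wednesday's
- final target, as a percentage of the substrate and other conformer together charged, in Monday's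
- final target, as a percentage of the substrate and other conformer together charged, in Saturday's

- in a conversion other conformer counts as not yet reacted

Go through the given numbers and ask how far the outcome moves if each were off. Take the substrate: its share of the charge is 80.0% in the flasks asked about and 75.0% in the green run, so the percent scale differs little between them. Take the temperature next: from the blue run at −35 °C to the green run at 15 °C, which also differ in substrate, the first slope reads about 96.0 times greater, so an error in the temperature dependence weighs heavily. That factor is a poor one, though, because the first blue reading is about as large as the scatter of 0.5 percentage points.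

The coupling partner gives the scale. With 0.912 M against 0.96 M of substrate in the flasks asked about, it is the limiting reagent there. So count one coupling partner per target and take as the top of the scale the partner ceiling, the target that would stand if every coupling partner charged ended as target: 76.0%. Any error in 0.912 M moves it in step.

Now test the scale on the green run, whose ceiling is 95.0%, counted with substrate and other conformer together at 0.960 M against 0.912 M of coupling partner. Its last reading has reached 10.7% of that, yet its slope after 5.00 min reads 42.9% of the first slope. Treat the ceiling, then, as an upper bound.

The forecast gives 19% for Tuesday's, 1.6% for Wednesday's, 0.1% for Monday's and 45% for Saturday's, which is 59.2% of the ceiling, and it names Saturday's. It says: “That suggests a drain, probably substrate relaxing to the other conformer or target being lost.”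

The flasks give 14.3% for Tuesday's, 1.74% for Wednesday's, 0.0489% for Monday's and 6.77% for Saturday's, so Tuesday's holds the most.

    coupling partner → decomposed reagent (k = 0.0703 s⁻¹, Ea = 86.0 kJ mol⁻¹)
    substrate + coupling partner ⇌ target (K = 6.50 M⁻¹, k = 0.0166 M⁻¹ s⁻¹, Ea = 68.0 kJ mol⁻¹, ΔH = −38.0 kJ mol⁻¹)
    coupling partner + other conformer → isomer of the product (k = 0.205 M⁻¹ s⁻¹, Ea = 53.0 kJ mol⁻¹)
    substrate ⇌ other conformer (K = 0.0176, k = 0.0236 s⁻¹, Ea = 93.0 kJ mol⁻¹, ΔH = −22.0 kJ mol⁻¹)
    other conformer ⇌ dormant form (K = 0.870, k = 0.00168 s⁻¹, Ea = 93.0 kJ mol⁻¹, ΔH = −44.0 kJ mol⁻¹)
    (constants at 60 °C)

In Saturday's, 0.765 M of decomposed reagent stands at 6.00 min, out of 0.912 M of coupling partner charged, and 0.26% of that charge is left. On the scale, Tuesday's target is 18.8% of its ceiling. The same flask charged with 0.36 M of coupling partner has a ceiling of 30.0%, and its target of 5.71% is 19.0% of that.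

The readings stem from a simulated flask with constants of no real substance; the scatter is artificial.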